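**Retrosynthetic overview**
- The target is a 2-methoxy-6-alkyl-1,4-benzoquinone. The acid is unmasked last from a tert-butyl ester, and the quinone comes from oxidative demethylation of a 4-methoxyphenol.
- The strategy rests on the single six-membered ring: the carbonyl carbons C1 and C4 are para, C2 carries the methoxy group, C6 carries the C15 acid chain, and C3 and C5 carry hydrogen.
- That ring is closed in one three-component benzannulation: carbene carbon → C4, alkyne CH → C5, alkyne C(chain) → C6, one CO ligand → C1, vinyl C(OMe) → C2, vinyl CH → C3. The new bonds are C4–C5, C6–C1 and C1–C2.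
- The carbene complex comes from Cr(CO)6, trimethylsilylacetylene and methanol; the alkyne comes from 15-bromopentadecanoic acid and lithium acetylide.

Key step: step 5

Assumption: carbene 7 is written as the (E)-isomer; because its vinyl β-carbon becomes aromatic C2, any (Z)-isomer present should converge on the same phenol.

**Step 1**
Reactants: 1 trimethylsilylacetylene; 2 chromium hexacarbonyl Cr(CO)6
Product: 5 pentacarbonyl[1-methoxy-3-(trimethylsilyl)prop-2-yn-1-ylidene]chromium, via lithium trimethylsilylacetylide 3 (not isolated), via lithium acyl chromate Li[(CO)5CrC(O)C≡CSiMe3] 4 (not isolated)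
Conditions: n-BuLi, THF, −78 °C; Cr(CO)6, −78 °C → rt; then Me3OBF4, CH2Cl2, 0 °C
Reagents that add atoms: trimethyloxonium tetrafluoroborate Me3OBF4, C[O+](C)C.F[B-](F)(F)F
Why: Fischer carbene synthesis, in which the acetylide adds to a CO ligand of Cr(CO)6 and the resulting acyl chromate is methylated on oxygen by the oxonium salt; the silyl cap keeps the alkynylcarbene stable enough to handle.

**Step 2**
Reactants: 5 pentacarbonyl[1-methoxy-3-(trimethylsilyl)prop-2-yn-1-ylidene]chromium
Product: 7 pentacarbonyl[(E)-1,3-dimethoxyprop-2-en-1-ylidene]chromium, via pentacarbonyl(1-methoxyprop-2-yn-1-ylidene)chromium 6 (not isolated)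
Conditions: NaOMe (0.1 equiv), MeOH/THF, −20 °C → rt
Reagents that add atoms: methanol, CO
Why: Methoxide should cleave the C(sp)–Si bond of the ynone-like alkynylcarbene, and methanol then adds to the electron-poor triple bond by Michael addition, a known entry to 2-alkoxyalkenyl carbene complexes; exchange at the carbene carbon is degenerate because the nucleophile is methoxide, and the (E)-isomer is expected to be the thermodynamic one.

**Step 3**
Reactants: 8 15-bromopentadecanoic acid; 9 lithium acetylide–ethylenediamine complex LiC≡CH·H2NCH2CH2NH2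
Product: 10 heptadec-16-ynoic acid
Conditions: 9 (3 equiv), DMSO, 10 °C → rt; then aq. HCl
Reagents that add atoms: none
Why: SN2 alkylation of lithium acetylide by the primary bromide in DMSO; the first equivalent of reagent turns the acid into an inert carboxylate.

**Step 4**
Reactants: 10 heptadec-16-ynoic acid
Product: 11 tert-butyl heptadec-16-ynoate
Conditions: Cl3CC(=NH)Ot-Bu (2 equiv), CH2Cl2/cyclohexane, rt
Reagents that add atoms: tert-butyl 2,2,2-trichloroacetimidate, CC(C)(C)OC(=N)C(Cl)(Cl)Cl
Why: Trichloroacetimidate esterification, in which the carboxylic acid protonates the imidate and is tert-butylated with loss of trichloroacetamide; the terminal alkyne is untouched.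

**Step 5**
Reactants: 7 pentacarbonyl[(E)-1,3-dimethoxyprop-2-en-1-ylidene]chromium; 11 tert-butyl heptadec-16-ynoate
Product: 13 tert-butyl 15-(2-hydroxy-3,5-dimethoxyphenyl)pentadecanoate, via tricarbonyl(η6-arene)chromium complex 12 (not isolated)
Conditions: 7 (1.3 equiv), THF (0.05 M), 55 °C, Ar; then air, rt
Reagents that add atoms: none
Why: Thermal loss of one cis CO from the zerovalent chromium carbene 7 opens a site for alkyne 11, which inserts into the Cr=C bond with its unsubstituted terminus on the carbene carbon (C4–C5) to give an η3-vinylcarbene, and migratory CO insertion then forms the η4-vinylketene (C6–C1). The dienylketene closes the only ring by a thermal 6π-electrocyclisation of the ketene carbon onto the methoxy-bearing vinyl terminus (C1–C2), and the cyclohexa-2,4-dienone tautomerises to the phenol, first held as the Cr(CO)3 complex 12 and freed by air. The closest known reaction type is the Dötz benzannulation of alkenyl(alkoxy)carbene chromium complexes with terminal alkynes, here with a 2-alkoxyvinyl group on the carbene. No stereocenter is formed, and the vinyl geometry is erased on aromatisation. Two selectivities are needed: the regiochemistry of insertion, which is steric and places the long chain next to the CO-derived C1 because the alkyne is terminal, and CO insertion over cyclopentannulation, which chromium, the alkoxy carbene, THF and moderate dilution favour. The para relationship of the carbene carbon (C4) and the inserted CO (C1) sets both future quinone carbonyls, with the methoxy on C2 and the chain on C6.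

**Step 6**
Reactants: 13 tert-butyl 15-(2-hydroxy-3,5-dimethoxyphenyl)pentadecanoate
Product: 14 tert-butyl 15-(5-methoxy-3,6-dioxocyclohexa-1,4-dien-1-yl)pentadecanoate
Conditions: (NH4)2Ce(NO3)6 (2.2 equiv), MeCN/H2O, 0 °C
Reagents that add atoms: water, O
Why: Oxidative demethylation, in which two-electron oxidation of the para-methoxyphenol by tetravalent cerium gives an oxocarbenium ion at C4 that water traps with loss of methanol; a short reaction at 0 °C should spare the tert-butyl ester.

**Step 7**
Reactants: 14 tert-butyl 15-(5-methoxy-3,6-dioxocyclohexa-1,4-dien-1-yl)pentadecanoate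
Product: 15 15-(5-methoxy-3,6-dioxocyclohexa-1,4-dien-1-yl)pentadecanoic acid
Conditions: CF3CO2H/CH2Cl2 (1:3), 0 °C → rt
Reagents that add atoms: none
Why: Acidolysis of the tert-butyl ester by E1 loss of 2-methylpropene under anhydrous acid; the electron-poor methoxyquinone is not alkylated by the cation, which is why the ester is removed after the oxidation.

**Compound list**
1 | trimethylsilylacetylene | C#C[Si](C)(C)C | starting material
2 | chromium hexacarbonyl Cr(CO)6 | O=C=[Cr](=C=O)(=C=O)(=C=O)(=C=O)=C=O | starting material
3 | lithium trimethylsilylacetylide | [Li]C#C[Si](C)(C)C | intermediate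
4 | lithium pentacarbonyl[1-oxido-3-(trimethylsilyl)prop-2-yn-1-ylidene]chromate | [Li+].[O-]C(C#C[Si](C)(C)C)=[Cr](=C=O)(=C=O)(=C=O)(=C=O)=C=O | intermediate
5 | pentacarbonyl[1-methoxy-3-(trimethylsilyl)prop-2-yn-1-ylidene]chromium | COC(C#C[Si](C)(C)C)=[Cr](=C=O)(=C=O)(=C=O)(=C=O)=C=O | intermediate
6 | pentacarbonyl(1-methoxyprop-2-yn-1-ylidene)chromium | COC(C#C)=[Cr](=C=O)(=C=O)(=C=O)(=C=O)=C=O | intermediate
7 | pentacarbonyl[(E)-1,3-dimethoxyprop-2-en-1-ylidene]chromium | COC(/C=C/OC)=[Cr](=C=O)(=C=O)(=C=O)(=C=O)=C=O | intermediate
8 | 15-bromopentadecanoic acid | BrCCCCCCCCCCCCCCC(=O)O | starting material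
9 | lithium acetylide–ethylenediamine complex | [Li]C#C.NCCN | starting material
10 | heptadec-16-ynoic acid | C#CCCCCCCCCCCCCCCCC(=O)O | intermediate
11 | tert-butyl heptadec-16-ynoate | C#CCCCCCCCCCCCCCCCC(=O)OC(C)(C)C | intermediate
12 | tricarbonyl[η6-tert-butyl 15-(2-hydroxy-3,5-dimethoxyphenyl)pentadecanoate]chromium (arene and Cr(CO)3 fragment written separately) | COc1cc(OC)c(O)c(CCCCCCCCCCCCCCC(=O)OC(C)(C)C)c1.O=C=[Cr](=C=O)=C=O | intermediate
13 | tert-butyl 15-(2-hydroxy-3,5-dimethoxyphenyl)pentadecanoate | COc1cc(OC)c(O)c(CCCCCCCCCCCCCCC(=O)OC(C)(C)C)c1 | intermediate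
14 | tert-butyl 15-(5-methoxy-3,6-dioxocyclohexa-1,4-dien-1-yl)pentadecanoate | COC1=CC(=O)C=C(CCCCCCCCCCCCCCC(=O)OC(C)(C)C)C1=O | intermediate
15 | 15-(5-methoxy-3,6-dioxocyclohexa-1,4-dien-1-yl)pentadecanoic acid | COC1=CC(=O)C=C(CCCCCCCCCCCCCCC(=O)O)C1=O | target

**Total step count:** 7
**Longest linear sequence:** 5 steps (steps 1, 2, 5, 6, 7 or steps 3, 4, 5, 6, 7)

**Steps most likely to fail**

1. Step 5. The methoxy donor on the vinyl group may slow CO loss and CO insertion, so that cyclopentannulation or alkyne oligomerisation competes with phenol formation. The fallback leaves the carbene chemistry and sets out from bromo acid 8. Esterification with tert-butyl 2,2,2-trichloroacetimidate should give tert-butyl 15-bromopentadecanoate F1. Zinc insertion (Zn dust, cat. I2, DMA, 80 °C) should give (15-tert-butoxy-15-oxopentadecyl)zinc bromide F2. Commercial 2-bromo-6-methoxyphenol is benzylated (BnBr, K2CO3, DMF) to 2-(benzyloxy)-1-bromo-3-methoxybenzene F3. Negishi coupling of F2 with F3 (Pd(OAc)2, SPhos, THF/DMA) should give tert-butyl 15-[2-(benzyloxy)-3-methoxyphenyl]pentadecanoate F4. Hydrogenolysis (H2, Pd/C, EtOAc) frees tert-butyl 15-(2-hydroxy-3-methoxyphenyl)pentadecanoate F5. Teuber oxidation of this para-unsubstituted phenol with (KSO3)2NO in buffered aqueous acetone should return to the route at quinone ester 14.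

2. Step 2. Over-addition of methanol to an acetal, attack at the carbene carbon, or decomposition of the transient ethynylcarbene 6 may erode the conversion. The fallback builds the same complex by acylation and sets out from Cr(CO)6 2. Reduction with potassium graphite KC8 (THF, −78 °C) gives dipotassium pentacarbonylchromate K2Cr(CO)5 F6. This is acylated with (E)-3-methoxyacryloyl chloride F7, made from commercial (E)-3-methoxyacrylic acid and (COCl)2, to give potassium pentacarbonyl[(E)-3-methoxy-1-oxidoprop-2-en-1-ylidene]chromate F8. O-Methylation with Me3OBF4 returns to the route at carbene 7.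

3. Step 6. Competing demethylation at the C2 methoxy group (ortho-quinone formation), over-oxidation, or partial loss of the tert-butyl ester in the acidic oxidant may lower the purity. The fallback sets out from phenol 13 and uses oxidative dearomatisation with PhI(OAc)2 in methanol at 0 °C to give the quinone monoketal tert-butyl 15-(3,3,5-trimethoxy-6-oxocyclohexa-1,4-dien-1-yl)pentadecanoate F9. Treatment with CF3CO2H/H2O/CH2Cl2 then hydrolyses the ketal and cleaves the ester in one operation, returning to the route at target 15.

**Further compounds**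
F1 | step 5 | tert-butyl 15-bromopentadecanoate | BrCCCCCCCCCCCCCCC(=O)OC(C)(C)C
F2 | step 5 | (15-tert-butoxy-15-oxopentadecyl)zinc bromide | CC(C)(C)OC(=O)CCCCCCCCCCCCCC[Zn]Br
F3 | step 5 | 2-(benzyloxy)-1-bromo-3-methoxybenzene | COc1cccc(Br)c1OCc1ccccc1
F4 | step 5 | tert-butyl 15-[2-(benzyloxy)-3-methoxyphenyl]pentadecanoate | COc1cccc(CCCCCCCCCCCCCCC(=O)OC(C)(C)C)c1OCc1ccccc1
F5 | step 5 | tert-butyl 15-(2-hydroxy-3-methoxyphenyl)pentadecanoate | COc1cccc(CCCCCCCCCCCCCCC(=O)OC(C)(C)C)c1O
F6 | step 2 | dipotassium pentacarbonylchromate K2Cr(CO)5 | [K+].[K+].O=C=[Cr-2](=C=O)(=C=O)(=C=O)=C=O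
F7 | step 2 | (E)-3-methoxyacryloyl chloride | CO/C=C/C(Cl)=O
F8 | step 2 | potassium pentacarbonyl[(E)-3-methoxy-1-oxidoprop-2-en-1-ylidene]chromate | [K+].[O-]C(/C=C/OC)=[Cr](=C=O)(=C=O)(=C=O)(=C=O)=C=O
F9 | step 6 | tert-butyl 15-(3,3,5-trimethoxy-6-oxocyclohexa-1,4-dien-1-yl)pentadecanoate | COC1=CC(OC)(OC)C=C(CCCCCCCCCCCCCCC(=O)OC(C)(C)C)C1=O
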